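**Retrosynthetic overview**

- Target numbering is used for all compounds: ring A = C4a–C5–C6–C7–C8–C8a (OSO3H at C7, CH3 at C8); ring B = C1–C2–C3=C4–C4a–C8a.
- End game: sulfate from a C7 alcohol (from a C7 ketone); dienoic acid from a C1 hydroxymethyl group by oxidation and vinylogous Horner–Wadsworth–Emmons olefination.
- Key disconnection: the C7 carbonyl of ring A and the ring B alkene C3=C4 are joined through C6–C5–C4a (δ,ε-unsaturated ketone C7(=O)–C6–C5–C4a–C4=C3), the retron of an anionic oxy-Cope rearrangement. Opening ring A at C4a–C5 and adding a bond C3–C7 that the target lacks gives a 2-vinylbicyclo[2.2.2]oct-5-en-2-ol that already holds ring B.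
- This bicycle comes in one operation from 2,6-dimethylphenol and (2Z,4E)-4-methylhexa-2,4-dienoic acid (Wessely oxidation, then intramolecular Diels–Alder reaction). The lactone tether C8–O–CO–C1, a second temporary element, fixes regio- and stereochemistry and is cut with SmI2; the racemic lactone is resolved.
- Ring order: ring B first (inside the bicyclo[2.2.2]octene, step 3), ring A last (step 9), with the cis ring fusion set in that step.

Key step: step 9

Remark: the target is taken as the free hydrogen sulfate/carboxylic acid drawn; the last step liberates it from its dilithium salt with cold acid.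

**Route**

Step 1
Reactants: 1 (E)-2-methylbut-2-enal; 2 methyl bis(2,2,2-trifluoroethyl)phosphonoacetate
Product: 3 methyl (2Z,4E)-4-methylhexa-2,4-dienoate
Conditions: KN(SiMe3)2, 18-crown-6, THF, −78 °C
Reagents that add atoms: methyl bis(2,2,2-trifluoroethyl)phosphonoacetate, COC(=O)CP(=O)(OCC(F)(F)F)OCC(F)(F)F
Why: Still–Gennari modification of the Horner–Wadsworth–Emmons olefination: the trifluoroethyl phosphonate with a crown-separated potassium counter-ion should give the 2Z-enoate, and the E-trisubstituted alkene of 1 is not touched.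

Step 2
Reactants: 3 methyl (2Z,4E)-4-methylhexa-2,4-dienoate; 4 lithium hydroxide
Product: 5 (2Z,4E)-4-methylhexa-2,4-dienoic acid
Conditions: LiOH, THF/H2O, 0 °C to rt; then 1 M HCl to pH 3
Reagents that add atoms: lithium hydroxide, [Li+].[OH-]
Why: Saponification of the methyl ester; mild aqueous base at or below room temperature should not isomerise the 2Z double bond.

Step 3
Reactants: 6 2,6-dimethylphenol; 5 (2Z,4E)-4-methylhexa-2,4-dienoic acid
Product: 8 racemic 8-[(2E)-but-2-en-2-yl]-6,7a-dimethyl-3,3a,6,7a-tetrahydro-3,6-methano-1-benzofuran-2,7-dione (keto lactone), via racemic quinol ester 7 (not isolated)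
Conditions: Pb(OAc)4 (1.1 equiv), 5 (5 equiv, excess recovered by NaHCO3 extraction), CH2Cl2, 0 °C; then toluene, 110 °C
Reagents that add atoms: (2Z,4E)-4-methylhexa-2,4-dienoic acid, C/C=C(\C)/C=C\C(=O)O
Why: Wessely oxidation in the presence of an unsaturated acid followed by intramolecular Diels–Alder reaction of the quinol ester: tetravalent lead delivers the carboxylate to the methyl-bearing ortho carbon (C8), and the short ester tether lets the dienophile reach the C3=C4–C4a=C8a diene only with its α-carbon at C8a and on the face of the acyloxy group, so the carboxyl carbon ends at C1 syn to the C7–C8 bridge, the Z geometry puts the butenyl group at C2 on the same side (final C2/C8a relationship), and the C8 methyl is left syn to the etheno bridge.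

Step 4
Reactants: 8 racemic keto lactone
Product: 9 (3S,3aR,6S,7aS,8S)-8-[(2E)-but-2-en-2-yl]-6,7a-dimethyl-3,3a,6,7a-tetrahydro-3,6-methano-1-benzofuran-2,7-dione
Conditions: preparative supercritical-fluid chromatography, amylose tris(3,5-dimethylphenylcarbamate) on silica, CO2/MeOH, 35 °C
Reagents that add atoms: none
Why: Chromatographic resolution on a chiral stationary phase: the rigid, neutral lactone enantiomers should separate on a polysaccharide carbamate phase, and the antipode whose absolute configuration is confirmed as that of 9 (for example by anomalous-dispersion X-ray diffraction) is carried on.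

Step 5
Reactants: 9 enantiopure keto lactone
Product: 10 (1S,2R,3S,4S,7R)-3-[(2E)-but-2-en-2-yl]-4,7-dimethyl-8-oxobicyclo[2.2.2]oct-5-ene-2-carboxylic acid
Conditions: SmI2 (2.5 equiv), THF/MeOH, −78 °C; then aq. K2CO3, rt; 1 M HCl
Reagents that add atoms: none
Why: SmI2 reduction of an α-acyloxy ketone: electron transfer to the C7 ketone expels the carboxylate from C8, which removes the tether and frees the C1 carboxylic acid, and protonation of the resulting enolate (finished by the carbonate equilibration) should leave the C8 methyl syn to the etheno bridge because the other epimer would press it against the C1 carboxyl group that still points at the C7–C8 bridge.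

Step 6
Reactants: 10 keto acid; 11 vinylmagnesium bromide
Product: 12 (1S,2R,3S,4S,7R,8S)-3-[(2E)-but-2-en-2-yl]-8-ethenyl-8-hydroxy-4,7-dimethylbicyclo[2.2.2]oct-5-ene-2-carboxylic acid
Conditions: CeCl3 (3.5 equiv), vinylmagnesium bromide (3.5 equiv), THF, −78 °C to 0 °C; aq. citric acid
Reagents that add atoms: vinylmagnesium bromide, C=C[Mg]Br
Why: Organocerium 1,2-addition: after the first equivalent has deprotonated the acid, the weakly basic vinylcerium reagent should add to the hindered, enolisable C7 ketone from the etheno-bridge face, the other face being covered by the C2 butenyl group, which places the vinyl group syn to C4=C4a as the rearrangement requires (new stereocentre C7).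

Step 7
Reactants: 12 hydroxy acid; 13 (trimethylsilyl)diazomethane
Product: 15 methyl (1S,2S,3S,4S,7R,8S)-3-[(2E)-but-2-en-2-yl]-8-ethenyl-8-hydroxy-4,7-dimethylbicyclo[2.2.2]oct-5-ene-2-carboxylate, via cis methyl ester 14 (not isolated)
Conditions: Me3SiCHN2, toluene/MeOH, 0 °C; concentrate; NaOMe (0.3 equiv), MeOH, 50 °C
Reagents that add atoms: (trimethylsilyl)diazomethane, C[Si](C)(C)C=[N+]=[N-]
Why: Methyl ester formation with the diazoalkane followed by base-mediated epimerisation α to the ester: the C1 ester, eclipsed with the cis C2 butenyl group on the two-carbon bridge, should relax to the trans isomer (ester syn to the etheno bridge), which is the C1 configuration of the target, while C8 is no longer epimerisable because C7 is a carbinol.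

Step 8
Reactants: 15 trans hydroxy ester
Product: 16 (1S,2S,3R,4R,7S,8S)-7-[(2E)-but-2-en-2-yl]-2-ethenyl-8-(hydroxymethyl)-1,3-dimethylbicyclo[2.2.2]oct-5-en-2-ol
Conditions: LiAlH4, THF, 0 °C; H2O work-up
Reagents that add atoms: none
Why: LiAlH4 reduction of the ester to the primary alcohol, which removes the only group that would not survive KH and leaves the tertiary allylic alcohol and the alkenes untouched.

Step 9
Reactants: 16 bicyclic diol
Product: 19 (1R,4aS,7S,8S,8aR)-7-[(2E)-but-2-en-2-yl]-8-(hydroxymethyl)-1,6-dimethyl-3,4,4a,7,8,8a-hexahydronaphthalen-2(1H)-one, via dipotassium dialkoxide 17 (not isolated), via dipotassium enolate 18 (not isolated)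
Conditions: KH (4 equiv), 18-crown-6 (2.5 equiv), THF, 0 °C to 50 °C; then sat. aq. NH4Cl, −78 °C
Reagents that add atoms: none
Why: KH and 18-crown-6 convert both hydroxyl groups into the crown-separated dialkoxide 17, in which the C7 alkoxide weakens the adjacent C3–C7 bond so that the 1,5-diene C5=C6–C7–C3–C4=C4a undergoes a concerted, charge-accelerated [3,3]-sigmatropic shift that forms C4a–C5, cleaves the temporary C3–C7 bond, moves the ring B alkene to C3=C4 and leaves enolate 18 (C6=C7–O−), which is protonated at C6 on work-up. The closest known reaction type is the anionic oxy-Cope rearrangement of 2-vinylbicyclo[2.2.2]oct-5-en-2-ols to cis-fused octalones. Ring A (C4a–C5–C6–C7–C8–C8a) is closed by the new C4a–C5 σ-bond through the boat-shaped six-centre transition state that the bicycle enforces, that is by sigmatropic transposition of the bicyclo[2.2.2]octene into the bicyclo[4.4.0]decene and not by an ionic or radical cyclisation, while ring B passes through intact. The only new stereocentre is C4a: the vinyl terminus C5 is held on the face of C4a that is turned toward the C7–C8 bridge, so C4a–C5 is formed cis to C8a–C8 (cis ring fusion, 4aS), and C1, C2, C8 and C8a are carried over unchanged. The step needs periselectivity for the [3,3] shift over C3–C7 fragmentation or a [1,3] shift, which the syn orientation of the vinyl group toward the etheno bridge (set in step 6) and the eclipsing strain of the bicycle secure, and it needs a regiodefined enolate, which the mechanism delivers toward C6 only so that the C8 stereocentre is not deprotonated. The remote primary alkoxide is a spectator that keeps the C1 side chain at the alcohol level needed afterwards.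

Step 10
Reactants: 19 keto alcohol
Product: 20 (1R,2S,4aS,7S,8S,8aR)-7-[(2E)-but-2-en-2-yl]-8-(hydroxymethyl)-1,6-dimethyl-1,2,3,4,4a,7,8,8a-octahydronaphthalen-2-ol
Conditions: Li (10 equiv), NH3(l)/THF, −78 °C; then solid NH4Cl
Reagents that add atoms: none
Why: Dissolving-metal reduction of a ketone: the C7 carbanion/alkoxide should be protonated to the more stable equatorial alcohol, cis to the C8 methyl and trans to the axial C8a–C1 bond (the epimer would have OH 1,3-diaxial to C1), which sets C7 as 7S in target numbering, and the isolated trisubstituted alkenes are inert.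

Step 11
Reactants: 20 diol
Product: 21 (1S,2S,4aS,7S,8R,8aS)-2-[(2E)-but-2-en-2-yl]-7-hydroxy-3,8-dimethyl-1,2,4a,5,6,7,8,8a-octahydronaphthalene-1-carbaldehyde
Conditions: TEMPO (0.1 equiv), PhI(OAc)2 (1.1 equiv), CH2Cl2, rt
Reagents that add atoms: none
Why: Oxoammonium (TEMPO) oxidation, selective for the unhindered primary alcohol over the hindered secondary C7–OH; the C1 stereocentre α to the aldehyde already has the more stable configuration, trans to both neighbours.

Step 12
Reactants: 21 hydroxy aldehyde; 22 triethyl (E)-4-phosphonocrotonate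
Product: 23 ethyl (2E,4E)-5-[(1S,2S,4aS,7S,8R,8aR)-2-[(2E)-but-2-en-2-yl]-7-hydroxy-3,8-dimethyl-1,2,4a,5,6,7,8,8a-octahydronaphthalen-1-yl]penta-2,4-dienoate
Conditions: 22 (2.2 equiv), LiN(SiMe3)2 (2.2 equiv), THF, −78 °C to 0 °C
Reagents that add atoms: triethyl (E)-4-phosphonocrotonate, CCOC(=O)/C=C/CP(=O)(OCC)OCC
Why: Vinylogous Horner–Wadsworth–Emmons olefination: the lithiated phosphonocrotonate reacts at its α-carbon with the aldehyde and should give the new double bond E, so the 2E,4E-dienoate results, with the C7 hydroxyl carried as its lithium alkoxide.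

Step 13
Reactants: 23 hydroxy dienoate; 24 sulfur trioxide–pyridine complex
Product: 25 pyridinium (1S,2S,4aS,7S,8R,8aR)-7-yl sulfate of 23 (pyridinium salt of the C7 sulfate monoester, ethyl ester intact)
Conditions: SO3·pyridine (5 equiv), pyridine, 50 °C
Reagents that add atoms: sulfur trioxide–pyridine complex, O=S(=O)([O-])[n+]1ccccc1
Why: O-Sulfonation of the secondary alcohol with the SO3·pyridine complex, a mild electrophile that should not touch the alkenes or the dienoate; the C7–O bond is not broken, so the configuration is retained.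

Step 14
Reactants: 25 pyridinium sulfate; 4 lithium hydroxide
Product: 26 (2E,4E)-5-[(1S,2S,4aS,7S,8R,8aR)-2-[(2E)-but-2-en-2-yl]-3,8-dimethyl-7-(sulfooxy)-1,2,4a,5,6,7,8,8a-octahydronaphthalen-1-yl]penta-2,4-dienoic acid
Conditions: LiOH (6 equiv), THF/MeOH/H2O, rt; then 1 M HCl, 0 °C, to pH 1–2; C18 desalting
Reagents that add atoms: lithium hydroxide, [Li+].[OH-]
Why: Saponification of the ethyl ester, to which the sulfate monoester anion is inert at room temperature; brief cold acidification then gives the free acid form of both acidic groups.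

**Compound list**

1 | (E)-2-methylbut-2-enal (tiglic aldehyde) | C/C=C(\C)C=O | starting material
2 | methyl bis(2,2,2-trifluoroethyl)phosphonoacetate | COC(=O)CP(=O)(OCC(F)(F)F)OCC(F)(F)F | starting material
3 | methyl (2Z,4E)-4-methylhexa-2,4-dienoate | C/C=C(\C)/C=C\C(=O)OC | intermediate
4 | lithium hydroxide | [Li+].[OH-] | starting material
5 | (2Z,4E)-4-methylhexa-2,4-dienoic acid | C/C=C(\C)/C=C\C(=O)O | intermediate
6 | 2,6-dimethylphenol | Cc1cccc(C)c1O | starting material
7 | racemic 1,3-dimethyl-2-oxocyclohexa-3,5-dien-1-yl (2Z,4E)-4-methylhexa-2,4-dienoate (quinol ester, both enantiomers) | C/C=C(\C)/C=C\C(=O)O[C@@]1(C)C=CC=C(C)C1=O.C/C=C(\C)/C=C\C(=O)O[C@]1(C)C=CC=C(C)C1=O | intermediate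
8 | racemic 8-[(2E)-but-2-en-2-yl]-6,7a-dimethyl-3,3a,6,7a-tetrahydro-3,6-methano-1-benzofuran-2,7-dione (both enantiomers) | C/C=C(\C)[C@H]1[C@]2(C)C=C[C@@H]3[C@H]1C(=O)O[C@]3(C)C2=O.C/C=C(\C)[C@@H]1[C@@]2(C)C=C[C@H]3[C@@H]1C(=O)O[C@@]3(C)C2=O | intermediate
9 | (3S,3aR,6S,7aS,8S)-8-[(2E)-but-2-en-2-yl]-6,7a-dimethyl-3,3a,6,7a-tetrahydro-3,6-methano-1-benzofuran-2,7-dione | C/C=C(\C)[C@H]1[C@]2(C)C=C[C@@H]3[C@H]1C(=O)O[C@]3(C)C2=O | intermediate
10 | (1S,2R,3S,4S,7R)-3-[(2E)-but-2-en-2-yl]-4,7-dimethyl-8-oxobicyclo[2.2.2]oct-5-ene-2-carboxylic acid (carboxyl and butenyl syn to the keto bridge, C7 methyl syn to the etheno bridge) | C/C=C(\C)[C@H]1[C@]2(C)C=C[C@H]([C@H]1C(O)=O)[C@@H](C)C2=O | intermediate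
11 | vinylmagnesium bromide | C=C[Mg]Br | starting material
12 | (1S,2R,3S,4S,7R,8S)-3-[(2E)-but-2-en-2-yl]-8-ethenyl-8-hydroxy-4,7-dimethylbicyclo[2.2.2]oct-5-ene-2-carboxylic acid (vinyl syn to the etheno bridge) | C/C=C(\C)[C@H]1[C@]2(C)C=C[C@H]([C@H]1C(O)=O)[C@@H](C)[C@@]2(O)C=C | intermediate
13 | (trimethylsilyl)diazomethane | C[Si](C)(C)C=[N+]=[N-] | starting material
14 | methyl (1S,2R,3S,4S,7R,8S)-3-[(2E)-but-2-en-2-yl]-8-ethenyl-8-hydroxy-4,7-dimethylbicyclo[2.2.2]oct-5-ene-2-carboxylate (ester cis to butenyl) | C/C=C(\C)[C@H]1[C@]2(C)C=C[C@H]([C@H]1C(=O)OC)[C@@H](C)[C@@]2(O)C=C | intermediate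
15 | methyl (1S,2S,3S,4S,7R,8S)-3-[(2E)-but-2-en-2-yl]-8-ethenyl-8-hydroxy-4,7-dimethylbicyclo[2.2.2]oct-5-ene-2-carboxylate (ester trans to butenyl, syn to the etheno bridge) | C/C=C(\C)[C@H]1[C@]2(C)C=C[C@H]([C@@H]1C(=O)OC)[C@@H](C)[C@@]2(O)C=C | intermediate
16 | (1S,2S,3R,4R,7S,8S)-7-[(2E)-but-2-en-2-yl]-2-ethenyl-8-(hydroxymethyl)-1,3-dimethylbicyclo[2.2.2]oct-5-en-2-ol | C/C=C(\C)[C@H]1[C@]2(C)C=C[C@H]([C@@H]1CO)[C@@H](C)[C@@]2(O)C=C | intermediate
17 | dipotassium dialkoxide of 16 | C/C=C(\C)[C@H]1[C@]2(C)C=C[C@H]([C@@H]1C[O-])[C@@H](C)[C@@]2([O-])C=C.[K+].[K+] | intermediate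
18 | dipotassium salt of the C6=C7 enolate and C1-CH2 alkoxide of 19 | C/C=C(\C)[C@H]1C(C)=C[C@H]2CC=C([O-])[C@H](C)[C@H]2[C@@H]1C[O-].[K+].[K+] | intermediate
19 | (1R,4aS,7S,8S,8aR)-7-[(2E)-but-2-en-2-yl]-8-(hydroxymethyl)-1,6-dimethyl-3,4,4a,7,8,8a-hexahydronaphthalen-2(1H)-one | C/C=C(\C)[C@H]1C(C)=C[C@H]2CCC(=O)[C@H](C)[C@H]2[C@@H]1CO | intermediate
20 | (1R,2S,4aS,7S,8S,8aR)-7-[(2E)-but-2-en-2-yl]-8-(hydroxymethyl)-1,6-dimethyl-1,2,3,4,4a,7,8,8a-octahydronaphthalen-2-ol | C/C=C(\C)[C@H]1C(C)=C[C@H]2CC[C@H](O)[C@H](C)[C@H]2[C@@H]1CO | intermediate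
21 | (1S,2S,4aS,7S,8R,8aS)-2-[(2E)-but-2-en-2-yl]-7-hydroxy-3,8-dimethyl-1,2,4a,5,6,7,8,8a-octahydronaphthalene-1-carbaldehyde | C/C=C(\C)[C@H]1C(C)=C[C@H]2CC[C@H](O)[C@H](C)[C@H]2[C@@H]1C=O | intermediate
22 | triethyl (E)-4-phosphonocrotonate | CCOC(=O)/C=C/CP(=O)(OCC)OCC | starting material
23 | ethyl (2E,4E)-5-[(1S,2S,4aS,7S,8R,8aR)-2-[(2E)-but-2-en-2-yl]-7-hydroxy-3,8-dimethyl-1,2,4a,5,6,7,8,8a-octahydronaphthalen-1-yl]penta-2,4-dienoate | C/C=C(\C)[C@H]1C(C)=C[C@H]2CC[C@H](O)[C@H](C)[C@H]2[C@@H]1/C=C/C=C/C(=O)OCC | intermediate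
24 | sulfur trioxide–pyridine complex | O=S(=O)([O-])[n+]1ccccc1 | starting material
25 | pyridinium salt of the C7 sulfate monoester of 23 | C/C=C(\C)[C@H]1C(C)=C[C@H]2CC[C@H](OS(=O)(=O)[O-])[C@H](C)[C@H]2[C@@H]1/C=C/C=C/C(=O)OCC.c1cc[nH+]cc1 | intermediate
26 | (2E,4E)-5-[(1S,2S,4aS,7S,8R,8aR)-2-[(2E)-but-2-en-2-yl]-3,8-dimethyl-7-(sulfooxy)-1,2,4a,5,6,7,8,8a-octahydronaphthalen-1-yl]penta-2,4-dienoic acid | C/C=C(\C)[C@H]1C(C)=C[C@H]2CC[C@H](OS(=O)(=O)O)[C@H](C)[C@H]2[C@@H]1/C=C/C=C/C(=O)O | target

**Step count and risks**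

Total steps: 14. Longest linear sequence: 14 steps (1 to 26; 2,6-dimethylphenol 6 enters at step 3).

Steps most likely to fail, with fallbacks:

Step 3. What may go wrong: transfer of acetate instead of the dienoate from lead, attack at the free para position of the phenol, and dimerisation of dienone 7 outrunning the cycloaddition of the Z-disubstituted dienophile. The fallback sets out from 3 and returns at 10; it replaces the ester tether by an ether tether and brings in the C8 methyl later.
- Reduction of 3 with iBu2AlH gives (2Z,4E)-4-methylhexa-2,4-dien-1-ol F1.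
- Oxidation of 2-methoxy-6-methylphenol F2 with PhI(OAc)2 in CH2Cl2 in the presence of F1 should give the racemic mixed-ketal masked o-benzoquinone F3.
- On warming, F3 should undergo the intramolecular Diels–Alder reaction to the racemic tricyclic keto ketal F4. It has the same C1/C2/C8a arrangement as 8, with CH2–O in place of C(=O)–O and OCH3 in place of the C8 methyl.
- Resolution as in step 4 gives the single enantiomer of the keto ketal F5.
- Excess SmI2 in THF/MeOH cleaves both C8–O bonds to the keto alcohol F6.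
- Its dianion (LiN(iPr)2, then MeI) is methylated at C8, the only enolisable position, anti to the C1 hydroxymethyl arm, to give the C8-methyl keto alcohol F7.
- TEMPO/PhI(OAc)2 in MeCN/H2O oxidises the primary alcohol of F7 to the acid 10.

Step 6. What may go wrong: enolisation or simple non-reaction at the C7 ketone, which is flanked by a quaternary and a tertiary carbon. The fallback sets out from 10 and returns at 12; it brings in the two carbons as an alkyne and adjusts the oxidation level afterwards. Ethynylmagnesium bromide with CeCl3, a slimmer sp-hybridised nucleophile, should add from the same face to give the ethynyl carbinol acid F8. Semihydrogenation (H2, Pd/CaCO3 poisoned with Pb(OAc)2, quinoline) then gives 12.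

Step 10. What may go wrong: kinetic protonation of the C7 carbanion from the open face, giving the axial alcohol or a mixture of C7 epimers. The fallback sets out from 19 and returns at 20 without a new compound. It replaces thermodynamic control by intramolecular hydride delivery: with Me4NBH(OAc)3 in MeCN/AcOH at −20 °C the C1 hydroxymethyl group, which lies over the same face of ring A as the axial C8a–C1 bond, binds boron and should pass hydride to that face of C7, which gives the same 7S alcohol.

Further compounds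
F1 | step 3 | (2Z,4E)-4-methylhexa-2,4-dien-1-ol | C/C=C(\C)/C=C\CO
F2 | step 3 | 2-methoxy-6-methylphenol | COc1cccc(C)c1O
F3 | step 3 | racemic 6-methoxy-2-methyl-6-{[(2Z,4E)-4-methylhexa-2,4-dien-1-yl]oxy}cyclohexa-2,4-dien-1-one (both enantiomers) | C/C=C(\C)/C=C\CO[C@@]1(OC)C=CC=C(C)C1=O.C/C=C(\C)/C=C\CO[C@]1(OC)C=CC=C(C)C1=O
F4 | step 3 | racemic tricyclic keto ketal, 8-[(2E)-but-2-en-2-yl]-7a-methoxy-6-methyl-3,3a,6,7a-tetrahydro-3,6-methano-1-benzofuran-7(2H)-one (both enantiomers) | C/C=C(\C)[C@H]1[C@]2(C)C=C[C@@H]3[C@H]1CO[C@]3(OC)C2=O.C/C=C(\C)[C@@H]1[C@@]2(C)C=C[C@H]3[C@@H]1CO[C@@]3(OC)C2=O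
F5 | step 3 | single enantiomer of the tricyclic keto ketal | C/C=C(\C)[C@H]1[C@]2(C)C=C[C@@H]3[C@H]1CO[C@]3(OC)C2=O
F6 | step 3 | 7-[(2E)-but-2-en-2-yl]-8-(hydroxymethyl)-1-methylbicyclo[2.2.2]oct-5-en-2-one (butenyl and hydroxymethyl syn to the keto bridge) | C/C=C(\C)[C@H]1[C@]2(C)C=C[C@H]([C@H]1CO)CC2=O
F7 | step 3 | 7-[(2E)-but-2-en-2-yl]-8-(hydroxymethyl)-1,3-dimethylbicyclo[2.2.2]oct-5-en-2-one (C3 methyl syn to the etheno bridge) | C/C=C(\C)[C@H]1[C@]2(C)C=C[C@H]([C@H]1CO)[C@@H](C)C2=O
F8 | step 6 | 3-[(2E)-but-2-en-2-yl]-8-ethynyl-8-hydroxy-4,7-dimethylbicyclo[2.2.2]oct-5-ene-2-carboxylic acid (configuration as in 12) | C/C=C(\C)[C@H]1[C@]2(C)C=C[C@H]([C@H]1C(O)=O)[C@@H](C)[C@@]2(O)C#C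
F0 | step 10 | none | none
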